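A direct plan would acylate phloroglucinol A1 with 2-methoxy-6-methylbenzoyl chloride A2 (AlCl3) to the trihydroxybenzophenone A3, methylate its 4-OH with one equivalent of a methylating agent to A4, bridge two molecules of A4 with formaldehyde to the dimer A5, and finish by a twofold C–H borylation/oxidation ([Ir(OMe)(cod)]2, 4,4'-di-tert-butyl-2,2'-bipyridine, B2pin2; then H2O2) that adds the missing OH to each ring B.
Its weakest step would be this closing double C–H hydroxylation: it would have no close precedent on a free, ketone-chelated polyphenol, would have to succeed twice on the most precious material, and would be needed only because ring B was bought one oxygen short.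
The mono-O-methylation of triol A3 would rest on a small acidity difference between three phenols, so over-methylated and regioisomeric ethers would be expected.
The AlCl3 acylation would have to forge a tetra-ortho-substituted ketone on unprotected phloroglucinol while exposing the new ortho-methoxy ketone to a Lewis acid that cleaves such ethers.
The target is achiral, so no stereocentre or ring closure would be at stake; the weakness would lie in chemoselectivity and in the late placement of risk.

Plan of the new route
Each ring B is a 1,3-dioxygenated benzene with the ketone carbon (C1') and the methyl carbon (C6') on adjacent atoms, so it is cut at C1'–C2' and C5'–C6' into a but-2-ynoyl ketone and the four-carbon diene 1,1-dimethoxy-3-(trimethylsilyloxy)buta-1,3-diene. The twofold axis through the CH2 bridge lets both B rings be cut at once (two-directional Diels–Alder/aromatisation).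
The bis-ynone is then cut at its two C(=O)–C≡C bonds (propynyl Grignard addition to a dialdehyde), and the dialdehyde at its two Ar–CH2 bonds (formaldehyde bridging of purchased 2,6-dihydroxy-4-methoxybenzaldehyde).
Ring order: ring A is bought, the diarylmethane is assembled first, and both B rings are built last from open-chain carbons; no benzophenone exists before the key step.
The weak steps vanish: ring B is formed with OMe and OH already differentiated (no C–H hydroxylation), the only ring A methyl ether is purchased (no selective methylation), and the hindered ketone carbon sits on ring A as a formyl group before ring B exists (no Friedel–Crafts acylation).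

Key step: step 8

Remark on the chemistry: 2,6-dihydroxy-4-methoxybenzaldehyde, acetyl chloride and 1,1-dichloroethene are taken as catalogue compounds; the two carbinol centres of compound 5 are formed without control and are removed in step 4.

Step 1
Reactants: 1 2,6-dihydroxy-4-methoxybenzaldehyde (two equivalents)
Product: 3 3,3'-methylenebis(2,6-dihydroxy-4-methoxybenzaldehyde), via hydroxymethyl aldehyde 2 (not isolated)
Conditions: 37% aq. CH2O (0.48 equiv, slow addition), KOH (20 mol %), MeOH/H2O, 0 °C → rt; AcOH to pH 5
Reagents that add atoms: formaldehyde, C=O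
Why: Base-catalysed hydroxymethylation (Lederer–Manasse) followed by ortho-quinone-methide formation and capture by a second phenolate should give the methylene-bridged dimer, since the formyl group blocks the carbon between the two hydroxyls, the two remaining ring carbons are equivalent so only one regioisomer can form, and a deficit of CH2O on the inexpensive monomer limits oligomers; no stereocentre is created.

Step 2
Reactants: 3 3,3'-methylenebis(2,6-dihydroxy-4-methoxybenzaldehyde)
Product: 4 3,3'-methylenebis[2,6-bis(benzyloxy)-4-methoxybenzaldehyde]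
Conditions: BnBr (5 equiv), K2CO3 (6 equiv), DMF, 60 °C
Reagents that add atoms: benzyl bromide, BrCc1ccccc1
Why: Williamson O-benzylation of all four phenols (warm DMF overcomes the chelation to the formyl groups) should remove every free ortho-hydroxyl that could later add to the ynones, and the non-enolisable aldehydes survive carbonate base.

Step 3
Reactants: 4 3,3'-methylenebis[2,6-bis(benzyloxy)-4-methoxybenzaldehyde]
Product: 5 bis[2,4-bis(benzyloxy)-3-(1-hydroxybut-2-yn-1-yl)-6-methoxyphenyl]methane (meso/racemic mixture)
Conditions: CH3C≡CMgBr (0.5 M in THF, 3 equiv), THF, −20 °C → 0 °C; sat. aq. NH4Cl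
Reagents that add atoms: 1-propynylmagnesium bromide, CC#C[Mg]Br
Why: Grignard 1,2-addition of an alkynyl nucleophile to the two non-enolisable aryl aldehydes should proceed at both ends; the two new carbinol centres form without control, which does not matter because step 4 converts both to ketones.

Step 4
Reactants: 5 bis[2,4-bis(benzyloxy)-3-(1-hydroxybut-2-yn-1-yl)-6-methoxyphenyl]methane
Product: 6 bis[2,4-bis(benzyloxy)-3-(but-2-ynoyl)-6-methoxyphenyl]methane
Conditions: Dess–Martin periodinane (2.6 equiv), CH2Cl2, 0 °C → rt; aq. Na2S2O3/NaHCO3 wash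
Reagents that add atoms: none
Why: Dess–Martin oxidation of the benzylic, propargylic secondary alcohols should give the bis-ynone under neutral, non-nucleophilic conditions that spare the benzyl ethers and the Michael-acceptor product, and it erases both stereocentres.

Step 5
Reactants: 7 acetyl chloride; 8 1,1-dichloroethene
Product: 10 4,4-dichlorobut-3-en-2-one, via 4,4,4-trichlorobutan-2-one 9 (not isolated)
Conditions: AlCl3 (1.1 equiv), CH2Cl2, 0 °C → rt; ice/aq. HCl; distil (loss of HCl)
Reagents that add atoms: none
Why: Friedel–Crafts-type (Kondakov) acylation of an alkene, in which the acetylium ion adds to the CH2 terminus of 1,1-dichloroethene to give a chlorine-stabilised cation that takes up chloride, and the trichloro ketone 9 loses HCl on distillation to the conjugated dichlorovinyl ketone.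

Step 6
Reactants: 10 4,4-dichlorobut-3-en-2-one
Product: 11 4,4-dimethoxybut-3-en-2-one
Conditions: NaOMe (2.1 equiv), MeOH, 0 °C → rt; filter, distil
Reagents that add atoms: sodium methoxide, C[O-].[Na+]
Why: Two successive addition–elimination (vinylic substitution) events at the β-carbon of the dichlorovinyl ketone should replace both chlorides by methoxide and give the acetylketene dimethyl acetal.

Step 7
Reactants: 11 4,4-dimethoxybut-3-en-2-one
Product: 12 1,1-dimethoxy-3-(trimethylsilyloxy)buta-1,3-diene
Conditions: Me3SiCl (1.3 equiv), Et3N (1.5 equiv), ZnCl2 (3 mol %), toluene, 40 °C; filter under N2, distil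
Reagents that add atoms: chlorotrimethylsilane, C[Si](C)(C)Cl
Why: Soft enolisation and O-silylation of the methyl ketone (standard silyl dienol ether formation) should give the cross-conjugated diene, because only the CH3 side of the ketone can enolise.

Step 8
Reactants: 6 bis[2,4-bis(benzyloxy)-3-(but-2-ynoyl)-6-methoxyphenyl]methane; 12 1,1-dimethoxy-3-(trimethylsilyloxy)buta-1,3-diene (6 equiv)
Product: 15 bis[2,4-bis(benzyloxy)-3-(4-hydroxy-2-methoxy-6-methylbenzoyl)-6-methoxyphenyl]methane, via twofold cyclohexadiene ketal cycloadduct 13 (not isolated), via bis(trimethylsilyl) ether 14 (not isolated)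
Conditions: toluene, 100 °C, sealed tube, N2; concentrate; then K2CO3 (20 mol %), MeOH, 0 °C → rt; aq. NH4Cl
Reagents that add atoms: none
Why: The electron-rich diene 12 bonds through its CH2 terminus (C4) to the methyl-bearing β-carbon of each ynone and through its acetal carbon (C1) to the α-carbon in a concerted but strongly asynchronous Diels–Alder reaction, the resulting 1,4-cyclohexadiene ketal 13 loses one MeOH per ring (1,4-elimination) to aromatise to 14, and K2CO3/MeOH then cleaves the two aryl silyl ethers. The closest known reaction type is the Diels–Alder/aromatisation of 1,1-dialkoxy-3-silyloxybutadienes with acetylenic esters and ketones to give resorcinol monomethyl ethers, here run twice on one molecule. Each ring B is closed by an intermolecular [4+2] cycloaddition that forms its C1'–C2' and C5'–C6' bonds, followed by the elimination; no stereocentre is created. The step needs regioselectivity, and the matched polarisation of the two partners secures it: the acetal carbon, which keeps one OMe, ends ortho to the ketone, the silyloxy carbon para to it and the alkyne methyl on the other ortho carbon, which is exactly the 2-methoxy-4-hydroxy-6-methyl pattern. It also needs both dienophiles to react, which the excess of 12 and the remoteness and equivalence of the two ynones should allow, while the benzyl ethers keep the ring A oxygens from adding to the ynones (chromone formation) or protonating the diene.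

Step 9
Reactants: 15 bis[2,4-bis(benzyloxy)-3-(4-hydroxy-2-methoxy-6-methylbenzoyl)-6-methoxyphenyl]methane
Product: 16 digriseophene A
Conditions: H2 (1 atm), 10% Pd/C, EtOAc/MeOH, rt
Reagents that add atoms: none
Why: Hydrogenolysis of the four benzyl aryl ethers under neutral conditions should release the four ring A phenols, while the twisted, tetra-ortho-substituted diaryl ketones and the diarylmethane resist reduction and no acid or electrophile is set free near the electron-rich rings.

Compound list
1 | 2,6-dihydroxy-4-methoxybenzaldehyde | COc1cc(O)c(C=O)c(O)c1 | starting material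
2 | 2,6-dihydroxy-3-(hydroxymethyl)-4-methoxybenzaldehyde | COc1cc(O)c(C=O)c(O)c1CO | intermediate (not isolated)
3 | 3,3'-methylenebis(2,6-dihydroxy-4-methoxybenzaldehyde) | COc1cc(O)c(C=O)c(O)c1Cc1c(OC)cc(O)c(C=O)c1O | intermediate
4 | 3,3'-methylenebis[2,6-bis(benzyloxy)-4-methoxybenzaldehyde] | COc1cc(OCc2ccccc2)c(C=O)c(OCc2ccccc2)c1Cc1c(OC)cc(OCc2ccccc2)c(C=O)c1OCc1ccccc1 | intermediate
5 | bis[2,4-bis(benzyloxy)-3-(1-hydroxybut-2-yn-1-yl)-6-methoxyphenyl]methane (meso/racemic mixture, configuration not controlled) | COc1cc(OCc2ccccc2)c(C(O)C#CC)c(OCc2ccccc2)c1Cc1c(OC)cc(OCc2ccccc2)c(C(O)C#CC)c1OCc1ccccc1 | intermediate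
6 | bis[2,4-bis(benzyloxy)-3-(but-2-ynoyl)-6-methoxyphenyl]methane | COc1cc(OCc2ccccc2)c(C(=O)C#CC)c(OCc2ccccc2)c1Cc1c(OC)cc(OCc2ccccc2)c(C(=O)C#CC)c1OCc1ccccc1 | intermediate
7 | acetyl chloride | CC(=O)Cl | starting material
8 | 1,1-dichloroethene | C=C(Cl)Cl | starting material
9 | 4,4,4-trichlorobutan-2-one | CC(=O)CC(Cl)(Cl)Cl | intermediate (not isolated)
10 | 4,4-dichlorobut-3-en-2-one | CC(=O)C=C(Cl)Cl | intermediate
11 | 4,4-dimethoxybut-3-en-2-one | CC(=O)C=C(OC)OC | intermediate
12 | 1,1-dimethoxy-3-(trimethylsilyloxy)buta-1,3-diene | C=C(O[Si](C)(C)C)C=C(OC)OC | intermediate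
13 | bis{2,4-bis(benzyloxy)-3-[6,6-dimethoxy-2-methyl-4-(trimethylsilyloxy)cyclohexa-1,4-diene-1-carbonyl]-6-methoxyphenyl}methane | COc1cc(OCc2ccccc2)c(C(=O)C2=C(C)CC(O[Si](C)(C)C)=CC2(OC)OC)c(OCc2ccccc2)c1Cc1c(OC)cc(OCc2ccccc2)c(C(=O)C2=C(C)CC(O[Si](C)(C)C)=CC2(OC)OC)c1OCc1ccccc1 | intermediate (not isolated)
14 | bis{2,4-bis(benzyloxy)-6-methoxy-3-[2-methoxy-6-methyl-4-(trimethylsilyloxy)benzoyl]phenyl}methane | COc1cc(OCc2ccccc2)c(C(=O)c2c(C)cc(O[Si](C)(C)C)cc2OC)c(OCc2ccccc2)c1Cc1c(OC)cc(OCc2ccccc2)c(C(=O)c2c(C)cc(O[Si](C)(C)C)cc2OC)c1OCc1ccccc1 | intermediate (not isolated)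
15 | bis[2,4-bis(benzyloxy)-3-(4-hydroxy-2-methoxy-6-methylbenzoyl)-6-methoxyphenyl]methane | COc1cc(OCc2ccccc2)c(C(=O)c2c(C)cc(O)cc2OC)c(OCc2ccccc2)c1Cc1c(OC)cc(OCc2ccccc2)c(C(=O)c2c(C)cc(O)cc2OC)c1OCc1ccccc1 | intermediate
16 | digriseophene A, bis[2,4-dihydroxy-3-(4-hydroxy-2-methoxy-6-methylbenzoyl)-6-methoxyphenyl]methane | COc1cc(O)c(C(=O)c2c(C)cc(O)cc2OC)c(O)c1Cc1c(OC)cc(O)c(C(=O)c2c(C)cc(O)cc2OC)c1O | target

Total step count: 9. Longest linear sequence: 6 steps (steps 1, 2, 3, 4, 8, 9, from compound 1); the diene branch (steps 5–7) is 3 steps.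

Steps most likely to fail

Step 8. The twofold cycloaddition may stall after one ring, or the diene may be lost to desilylation and self-condensation before both β-methyl ynones have reacted. Ring B would then be brought in preformed, setting out from 4. Commercial 3-methoxy-5-methylphenol would be silylated (i-Pr3SiCl, imidazole, DMF) to triisopropyl(3-methoxy-5-methylphenoxy)silane F2. Bromination para to the bulky silyloxy group (NBS, MeCN, 0 °C) should give (4-bromo-3-methoxy-5-methylphenoxy)triisopropylsilane F3. Bromine–lithium exchange (n-BuLi, THF, −78 °C) and addition of the aryllithium to both formyl groups of 4 would give bis{2,4-bis(benzyloxy)-3-[hydroxy(2-methoxy-6-methyl-4-(triisopropylsilyloxy)phenyl)methyl]-6-methoxyphenyl}methane F4. Dess–Martin oxidation would give bis{2,4-bis(benzyloxy)-6-methoxy-3-[2-methoxy-6-methyl-4-(triisopropylsilyloxy)benzoyl]phenyl}methane F5, and Bu4NF (THF, 0 °C) would cleave the two silyl ethers to come back to the route at 15.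

Step 1. The formaldehyde bridging may run on to trimers and higher oligomers, because each ring of the dimer keeps one nucleophilic carbon, or may stop at the hydroxymethyl stage. The two halves would then be joined stepwise in 1:1 stoichiometry, setting out from 1. A Mannich aminomethylation (dimethylmethylideneammonium iodide, CH2Cl2, rt) would give 3-[(dimethylamino)methyl]-2,6-dihydroxy-4-methoxybenzaldehyde F1, which would be isolated. Heating F1 with one equivalent of 1 (dioxane, 100 °C) would release the ortho-quinone methide by loss of Me2NH only in the presence of its trap, and the route would be rejoined at 3.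

Step 6. Methoxide may add a third time to the product ketene acetal or cleave the acetyl group instead of stopping at double vinylic substitution. The acetal carbon would then be introduced with both methoxy groups already in place, setting out from 7. C-acylation of commercial 1,1-dimethoxyethene (2 equiv, the second as HCl acceptor; Et2O, 0 °C) would give 11 directly, where the route is rejoined; this fallback makes no compound outside the list (F0).

Further compounds
F1 | step 1 | 3-[(dimethylamino)methyl]-2,6-dihydroxy-4-methoxybenzaldehyde | COc1cc(O)c(C=O)c(O)c1CN(C)C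
F2 | step 8 | triisopropyl(3-methoxy-5-methylphenoxy)silane | COc1cc(C)cc(O[Si](C(C)C)(C(C)C)C(C)C)c1
F3 | step 8 | (4-bromo-3-methoxy-5-methylphenoxy)triisopropylsilane | COc1cc(O[Si](C(C)C)(C(C)C)C(C)C)cc(C)c1Br
F4 | step 8 | bis{2,4-bis(benzyloxy)-3-[hydroxy(2-methoxy-6-methyl-4-(triisopropylsilyloxy)phenyl)methyl]-6-methoxyphenyl}methane (mixture of diastereomers) | COc1cc(OCc2ccccc2)c(C(O)c2c(C)cc(O[Si](C(C)C)(C(C)C)C(C)C)cc2OC)c(OCc2ccccc2)c1Cc1c(OC)cc(OCc2ccccc2)c(C(O)c2c(C)cc(O[Si](C(C)C)(C(C)C)C(C)C)cc2OC)c1OCc1ccccc1
F5 | step 8 | bis{2,4-bis(benzyloxy)-6-methoxy-3-[2-methoxy-6-methyl-4-(triisopropylsilyloxy)benzoyl]phenyl}methane | COc1cc(OCc2ccccc2)c(C(=O)c2c(C)cc(O[Si](C(C)C)(C(C)C)C(C)C)cc2OC)c(OCc2ccccc2)c1Cc1c(OC)cc(OCc2ccccc2)c(C(=O)c2c(C)cc(O[Si](C(C)C)(C(C)C)C(C)C)cc2OC)c1OCc1ccccc1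
F0 | step 6 | none | none
A1 | direct plan | phloroglucinol (benzene-1,3,5-triol) | Oc1cc(O)cc(O)c1
A2 | direct plan | 2-methoxy-6-methylbenzoyl chloride | COc1cccc(C)c1C(=O)Cl
A3 | direct plan | (2-methoxy-6-methylphenyl)(2,4,6-trihydroxyphenyl)methanone | COc1cccc(C)c1C(=O)c1c(O)cc(O)cc1O
A4 | direct plan | (2,6-dihydroxy-4-methoxyphenyl)(2-methoxy-6-methylphenyl)methanone | COc1cc(O)c(C(=O)c2c(C)cccc2OC)c(O)c1
A5 | direct plan | bis[2,4-dihydroxy-6-methoxy-3-(2-methoxy-6-methylbenzoyl)phenyl]methane | COc1cc(O)c(C(=O)c2c(C)cccc2OC)c(O)c1Cc1c(OC)cc(O)c(C(=O)c2c(C)cccc2OC)c1O
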